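**Retrosynthetic overview**

1. Rings are lettered A to E from the 2,4,6-trihydroxyphenyl end (A) to the 3,4,5-trihydroxyphenoxy end (E); all thirteen hydroxyls are carried as methyl ethers and freed in the last step with BBr3.
2. The plan rests on ring D, which has five neighbouring oxygen-bearing carbons (D1 bound through O to ring C, D6 bound through O to ring E, then D5, D4, D3) and one C–H (D2). D1, D6, D5 and D4 are taken from the four carbons of a squarate and D3–D2 from a 1-methoxyvinyl group, so ring D is closed by thermal ring expansion of a 4-(1-methoxyvinyl)cyclobutenone (new bond D1–D2), which leaves only the D1 hydroxyl free.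
3. The ring D–O–ring C bond comes from SNAr of the ring D phenol on 5-bromo-2-fluoroisophthalaldehyde, whose formyl groups become the C3 and C5 oxygens by Baeyer–Villiger oxidation. The ring C–O–ring B bond comes from Ullmann coupling of the ring C bromide with a ring A–B phenol, itself made by SNAr of 2,4,6-trimethoxyphenol on 2-fluoro-4,6-dimethoxybenzaldehyde and Baeyer–Villiger oxidation.
4. Ring D is the only ring built (step 4); rings A, B, C and E come from benzene starting materials.

Key step: step 4

Remark on the chemistry: 2,4,6-trimethoxyphenol is taken as a purchasable compound, while 5-bromo-2-fluoroisophthalaldehyde and 2-fluoro-4,6-dimethoxybenzaldehyde are prepared from common halides so that the route does not depend on their supply.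

**Route**

Step 1
Reactants: 1 squaric acid
Product: 2 squaric acid dichloride (3,4-dichlorocyclobut-3-ene-1,2-dione)
Conditions: SOCl2 (2.2 equiv), DMF (cat.), benzene, reflux
Reagents that add atoms: thionyl chloride, O=S(Cl)Cl
Why: Chlorodehydroxylation of the vinylogous acid through the DMF-derived chloroiminium catalyst is the standard preparation of this dichloride.

Step 2
Reactants: 2 squaric acid dichloride; 3 3,4,5-trimethoxyphenol
Product: 5 3-methoxy-4-(3,4,5-trimethoxyphenoxy)cyclobut-3-ene-1,2-dione, via 3-chloro-4-methoxycyclobut-3-ene-1,2-dione 4 (not isolated)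
Conditions: MeOH (1.0 equiv), iPr2NEt (1.0 equiv), CH2Cl2, −78 → −20 °C; then 3 (1.0 equiv), iPr2NEt (1.1 equiv), −20 → 0 °C; non-aqueous work-up
Reagents that add atoms: methanol, CO
Why: Two addition–elimination steps at the vinylogous acid chloride should give the mixed diester, because the first methoxy group slows a second methanolysis and the aryloxide, brought in last, displaces chloride but cannot displace methoxide, while the amine base keeps the electron-rich phenol reacting at oxygen.

Step 3
Reactants: 5 3-methoxy-4-(3,4,5-trimethoxyphenoxy)cyclobut-3-ene-1,2-dione; 6 methyl vinyl ether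
Product: 9 (±)-3,4-dimethoxy-4-(1-methoxyvinyl)-2-(3,4,5-trimethoxyphenoxy)cyclobut-2-en-1-one, via 1-methoxyvinyllithium 7 (not isolated), via lithium alkoxide adduct 8 (not isolated)
Conditions: 6 (1.3 equiv), tBuLi (1.15 equiv), THF, −78 → 0 °C; then 5, THF, −78 °C; then MeOTf (1.5 equiv), −78 → 0 °C; Et3N-deactivated silica
Reagents that add atoms: methyl triflate, COS(=O)(=O)C(F)(F)F
Why: 1,2-Addition of an organolithium to a squarate ester carbonyl should occur at the carbonyl conjugated through the ring double bond with the aryloxy group, which is the weaker donor and leaves that carbonyl the more electrophilic, and which is also flanked by the small methoxy group; MeOTf then O-methylates the tertiary lithium alkoxide in the cold, and the new quaternary carbon is formed racemic and is lost on aromatisation.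

Step 4
Reactants: 9 (±)-3,4-dimethoxy-4-(1-methoxyvinyl)-2-(3,4,5-trimethoxyphenoxy)cyclobut-2-en-1-one
Product: 12 3,4,5-trimethoxy-2-(3,4,5-trimethoxyphenoxy)phenol, via vinylketene 10 (not isolated), via cyclohexa-2,4-dienone tautomer 11 (not isolated)
Conditions: PhMe (0.02 M, degassed, base-washed glassware), 110 °C, Ar
Reagents that add atoms: none
Why: Heating should cleave the C1–C4 bond of the cyclobutenone by conrotatory 4π electrocyclic opening to the (Z)-dienylketene 10, in which the donor methoxy group of the sp3 carbon has rotated outward and the 1-methoxyvinyl group therefore lies next to the ketene. A thermal disrotatory 6π electrocyclisation then joins the ketene carbon to the vinyl CH2 (bond D1–D2) and closes ring D as the six-membered dienone 11, which enolises to the phenol. The closest known reaction type is the Moore ring expansion of squarate-derived 4-alkenyl-4-alkoxycyclobutenones to highly oxygenated phenols. No stereocentre is formed, and the racemic centre of 9 becomes aromatic carbon D4. The step needs the vinyl group to turn inward, which the outward preference of the methoxy group on the same carbon secures, and it needs the aryloxy group at D6, which is fixed by the constitution of 9. Dilute, degassed, acid-free solution should keep the ketene from dimerising or being trapped and the enol ether from hydrolysing.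

Step 5
Reactants: 13 5-bromo-2-fluoro-1,3-dimethylbenzene
Product: 14 5-bromo-1,3-bis(dibromomethyl)-2-fluorobenzene
Conditions: NBS (4.5 equiv), AIBN (cat.), PhCF3, reflux
Reagents that add atoms: N-bromosuccinimide, O=C1CCC(=O)N1Br
Why: Wohl–Ziegler radical bromination should place two bromines on each benzylic methyl group, a third being sterically slow, while the ring halogens are inert.

Step 6
Reactants: 14 5-bromo-1,3-bis(dibromomethyl)-2-fluorobenzene
Product: 15 5-bromo-2-fluoroisophthalaldehyde
Conditions: AgNO3 (4.4 equiv), acetone/H2O, reflux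
Reagents that add atoms: water, O
Why: Silver-assisted hydrolysis of benzylic gem-dibromides gives the aldehydes, and the acidic medium offers no nucleophile able to displace the activated fluoride.

Step 7
Reactants: 12 3,4,5-trimethoxy-2-(3,4,5-trimethoxyphenoxy)phenol; 15 5-bromo-2-fluoroisophthalaldehyde
Product: 16 5-bromo-2-[3,4,5-trimethoxy-2-(3,4,5-trimethoxyphenoxy)phenoxy]benzene-1,3-dicarbaldehyde
Conditions: K2CO3, DMF, rt → 50 °C
Reagents that add atoms: none
Why: SNAr of the phenoxide on the fluoride should be fast because both ortho formyl groups take up the charge of the Meisenheimer intermediate, whereas the bromide, meta to both, is not activated and stays.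

Step 8
Reactants: 16 5-bromo-2-[3,4,5-trimethoxy-2-(3,4,5-trimethoxyphenoxy)phenoxy]benzene-1,3-dicarbaldehyde
Product: 18 5-bromo-2-[3,4,5-trimethoxy-2-(3,4,5-trimethoxyphenoxy)phenoxy]benzene-1,3-diol, via bis-formate 17 (not isolated)
Conditions: mCPBA (2.4 equiv), CH2Cl2, 0 → 40 °C; then K2CO3 (cat.), MeOH, rt
Reagents that add atoms: mCPBA, OOC(=O)c1cccc(Cl)c1
Why: Twofold Baeyer–Villiger oxidation of the 2-aryloxybenzaldehyde units, with aryl migration assisted by the ortho ether oxygen, should give the aryl formates, which methanol cleaves to the phenols (a Dakin-type conversion overall); methyl ethers, diaryl ethers and the bromide are inert.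

Step 9
Reactants: 18 5-bromo-2-[3,4,5-trimethoxy-2-(3,4,5-trimethoxyphenoxy)phenoxy]benzene-1,3-diol
Product: 19 5-bromo-1,3-dimethoxy-2-[3,4,5-trimethoxy-2-(3,4,5-trimethoxyphenoxy)phenoxy]benzene
Conditions: MeI (3 equiv), K2CO3, DMF, rt
Reagents that add atoms: iodomethane, CI
Why: Williamson O-methylation of both phenols removes the acidic groups before the copper coupling and brings ring C to the same protecting group as the other rings.

Step 10
Reactants: 20 1-fluoro-3,5-dimethoxybenzene
Product: 22 2-fluoro-4,6-dimethoxybenzaldehyde, via iminium chloride 21 (not isolated)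
Conditions: POCl3, DMF, 0 → 70 °C; then H2O
Reagents that add atoms: N,N-dimethylformamide, CN(C)C=O; water, O
Why: Vilsmeier–Haack formylation should go mainly to the position para to one methoxy group and ortho to the other, next to the small fluorine, and not to the more crowded position between the two methoxy groups, as with other 1-substituted 3,5-dimethoxybenzenes.

Step 11
Reactants: 22 2-fluoro-4,6-dimethoxybenzaldehyde; 23 2,4,6-trimethoxyphenol
Product: 24 2,4-dimethoxy-6-(2,4,6-trimethoxyphenoxy)benzaldehyde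
Conditions: Cs2CO3, DMSO, 110 °C
Reagents that add atoms: none
Why: SNAr of the electron-rich phenoxide on the fluoride ortho to the formyl group should proceed on heating, since both methoxy groups are meta to the reacting carbon and place no charge on it.

Step 12
Reactants: 24 2,4-dimethoxy-6-(2,4,6-trimethoxyphenoxy)benzaldehyde
Product: 26 2,4-dimethoxy-6-(2,4,6-trimethoxyphenoxy)phenol, via aryl formate 25 (not isolated)
Conditions: mCPBA (1.2 equiv), CH2Cl2, 0 °C → rt; then K2CO3 (cat.), MeOH, rt
Reagents that add atoms: mCPBA, OOC(=O)c1cccc(Cl)c1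
Why: Baeyer–Villiger oxidation of a benzaldehyde with oxygen donors at both ortho positions and at the para position strongly favours aryl migration, and methanolysis of the formate frees the phenol.

Step 13
Reactants: 19 5-bromo-1,3-dimethoxy-2-[3,4,5-trimethoxy-2-(3,4,5-trimethoxyphenoxy)phenoxy]benzene; 26 2,4-dimethoxy-6-(2,4,6-trimethoxyphenoxy)phenol
Product: 27 1-{4-[2,4-dimethoxy-6-(2,4,6-trimethoxyphenoxy)phenoxy]-2,6-dimethoxyphenoxy}-3,4,5-trimethoxy-2-(3,4,5-trimethoxyphenoxy)benzene
Conditions: CuI (10 mol %), picolinic acid (20 mol %), K3PO4, DMSO, 100 °C, Ar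
Reagents that add atoms: none
Why: Ullmann-type copper-catalysed diaryl ether synthesis with the picolinic acid ligand tolerates phenols substituted at both ortho positions, the bromide carries no ortho substituent, and every other group is a methyl or diaryl ether inert to phosphate base.

Step 14
Reactants: 27 1-{4-[2,4-dimethoxy-6-(2,4,6-trimethoxyphenoxy)phenoxy]-2,6-dimethoxyphenoxy}-3,4,5-trimethoxy-2-(3,4,5-trimethoxyphenoxy)benzene
Product: 28 5-{4-[2,4-dihydroxy-6-(2,4,6-trihydroxyphenoxy)phenoxy]-2,6-dihydroxyphenoxy}-4-(3,4,5-trihydroxyphenoxy)benzene-1,2,3-triol (target CNP0243665.0)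
Conditions: BBr3 (30 equiv), CH2Cl2, −78 °C → rt, Ar; then degassed H2O
Reagents that add atoms: none
Why: Lewis acid-mediated cleavage of aryl methyl ethers (boron coordination, then bromide attack at methyl) should remove all thirteen methyl groups, while the diaryl ether bonds offer no carbon open to that attack; the oxidation-prone polyphenol is worked up with exclusion of air.

**Compound list**

1 | squaric acid | OC1=C(O)C(=O)C1=O | starting material
2 | squaric acid dichloride (3,4-dichlorocyclobut-3-ene-1,2-dione) | ClC1=C(Cl)C(=O)C1=O | intermediate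
3 | 3,4,5-trimethoxyphenol | COc1cc(O)cc(OC)c1OC | starting material
4 | 3-chloro-4-methoxycyclobut-3-ene-1,2-dione | COC1=C(Cl)C(=O)C1=O | intermediate
5 | 3-methoxy-4-(3,4,5-trimethoxyphenoxy)cyclobut-3-ene-1,2-dione | COC1=C(Oc2cc(OC)c(OC)c(OC)c2)C(=O)C1=O | intermediate
6 | methyl vinyl ether | COC=C | starting material
7 | 1-methoxyvinyllithium | [Li]C(=C)OC | intermediate
8 | lithium 2-methoxy-1-(1-methoxyvinyl)-4-oxo-3-(3,4,5-trimethoxyphenoxy)cyclobut-2-en-1-olate (racemic) | [Li]OC1(C(=C)OC)C(OC)=C(Oc2cc(OC)c(OC)c(OC)c2)C1=O | intermediate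
9 | (±)-3,4-dimethoxy-4-(1-methoxyvinyl)-2-(3,4,5-trimethoxyphenoxy)cyclobut-2-en-1-one | O=C1C(Oc2cc(OC)c(OC)c(OC)c2)=C(OC)C1(OC)C(=C)OC | intermediate
10 | (3Z)-3,4,5-trimethoxy-2-(3,4,5-trimethoxyphenoxy)hexa-1,3,5-trien-1-one (vinylketene) | O=C=C(Oc1cc(OC)c(OC)c(OC)c1)/C(OC)=C(OC)\C(OC)=C | intermediate
11 | 3,4,5-trimethoxy-2-(3,4,5-trimethoxyphenoxy)cyclohexa-2,4-dien-1-one | O=C1CC(OC)=C(OC)C(OC)=C1Oc1cc(OC)c(OC)c(OC)c1 | intermediate
12 | 3,4,5-trimethoxy-2-(3,4,5-trimethoxyphenoxy)phenol | Oc1cc(OC)c(OC)c(OC)c1Oc1cc(OC)c(OC)c(OC)c1 | intermediate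
13 | 5-bromo-2-fluoro-1,3-dimethylbenzene | Cc1cc(Br)cc(C)c1F | starting material
14 | 5-bromo-1,3-bis(dibromomethyl)-2-fluorobenzene | BrC(Br)c1cc(Br)cc(C(Br)Br)c1F | intermediate
15 | 5-bromo-2-fluoroisophthalaldehyde | O=Cc1cc(Br)cc(C=O)c1F | intermediate
16 | 5-bromo-2-[3,4,5-trimethoxy-2-(3,4,5-trimethoxyphenoxy)phenoxy]benzene-1,3-dicarbaldehyde | O=Cc1cc(Br)cc(C=O)c1Oc1cc(OC)c(OC)c(OC)c1Oc1cc(OC)c(OC)c(OC)c1 | intermediate
17 | 5-bromo-2-[3,4,5-trimethoxy-2-(3,4,5-trimethoxyphenoxy)phenoxy]-1,3-phenylene diformate | O=COc1cc(Br)cc(OC=O)c1Oc1cc(OC)c(OC)c(OC)c1Oc1cc(OC)c(OC)c(OC)c1 | intermediate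
18 | 5-bromo-2-[3,4,5-trimethoxy-2-(3,4,5-trimethoxyphenoxy)phenoxy]benzene-1,3-diol | Oc1cc(Br)cc(O)c1Oc1cc(OC)c(OC)c(OC)c1Oc1cc(OC)c(OC)c(OC)c1 | intermediate
19 | 5-bromo-1,3-dimethoxy-2-[3,4,5-trimethoxy-2-(3,4,5-trimethoxyphenoxy)phenoxy]benzene | COc1cc(Br)cc(OC)c1Oc1cc(OC)c(OC)c(OC)c1Oc1cc(OC)c(OC)c(OC)c1 | intermediate
20 | 1-fluoro-3,5-dimethoxybenzene | COc1cc(F)cc(OC)c1 | starting material
21 | N-(2-fluoro-4,6-dimethoxybenzylidene)-N-methylmethanaminium chloride | C[N+](C)=Cc1c(F)cc(OC)cc1OC.[Cl-] | intermediate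
22 | 2-fluoro-4,6-dimethoxybenzaldehyde | O=Cc1c(F)cc(OC)cc1OC | intermediate
23 | 2,4,6-trimethoxyphenol | COc1cc(OC)c(O)c(OC)c1 | starting material
24 | 2,4-dimethoxy-6-(2,4,6-trimethoxyphenoxy)benzaldehyde | O=Cc1c(OC)cc(OC)cc1Oc1c(OC)cc(OC)cc1OC | intermediate
25 | 2,4-dimethoxy-6-(2,4,6-trimethoxyphenoxy)phenyl formate | O=COc1c(OC)cc(OC)cc1Oc1c(OC)cc(OC)cc1OC | intermediate
26 | 2,4-dimethoxy-6-(2,4,6-trimethoxyphenoxy)phenol | Oc1c(OC)cc(OC)cc1Oc1c(OC)cc(OC)cc1OC | intermediate
27 | 1-{4-[2,4-dimethoxy-6-(2,4,6-trimethoxyphenoxy)phenoxy]-2,6-dimethoxyphenoxy}-3,4,5-trimethoxy-2-(3,4,5-trimethoxyphenoxy)benzene | COc1cc(OC)c(Oc2cc(OC)cc(OC)c2Oc2cc(OC)c(Oc3cc(OC)c(OC)c(OC)c3Oc3cc(OC)c(OC)c(OC)c3)c(OC)c2)c(OC)c1 | intermediate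
28 | 5-{4-[2,4-dihydroxy-6-(2,4,6-trihydroxyphenoxy)phenoxy]-2,6-dihydroxyphenoxy}-4-(3,4,5-trihydroxyphenoxy)benzene-1,2,3-triol (CNP0243665.0) | Oc1cc(O)c(Oc2cc(O)cc(O)c2Oc2cc(O)c(Oc3cc(O)c(O)c(O)c3Oc3cc(O)c(O)c(O)c3)c(O)c2)c(O)c1 | target

**Step count**

Total: 14 steps. Longest linear sequence: 9 steps (steps 1, 2, 3, 4, 7, 8, 9, 13, 14, from squaric acid).

**Steps most likely to fail**

Step 3. The vinyllithium may lose site selectivity and also attack the carbonyl next to the aryloxy-bearing carbon, or it may replace the aryloxy group by conjugate addition–elimination, so that the aryloxy group ends up on the wrong ring carbon or is lost. The fallback sets out from 2 and 3 and comes back at 9. The dichloride 2 would be esterified with two equivalents of 3 (iPr2NEt, CH2Cl2) to the symmetric diester 3,4-bis(3,4,5-trimethoxyphenoxy)cyclobut-3-ene-1,2-dione F1, whose two carbonyl groups are equivalent. Addition of 7 and capping with MeOTf as in step 3 would lead, through the lithium alkoxide lithium 1-(1-methoxyvinyl)-4-oxo-2,3-bis(3,4,5-trimethoxyphenoxy)cyclobut-2-en-1-olate F2, to 4-methoxy-4-(1-methoxyvinyl)-2,3-bis(3,4,5-trimethoxyphenoxy)cyclobut-2-en-1-one F3. NaOMe in MeOH/THF at −40 → 0 °C should then exchange only the aryloxy group on the β-carbon of the enone by conjugate addition–elimination (a vinylogous transesterification), releasing 3 and giving 9. The site of the aryloxy group is then set by which carbon is β to the carbonyl and no longer by a choice between two carbonyl groups.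

Step 8. In the peracid adducts of the two formyl groups hydride may migrate instead of aryl, because ring C is made electron-poor by bromine and by the second formyl group, which would lead to carboxylic acids; excess peracid may also oxidise the methoxylated rings D and E. The fallback sets out from 16 and comes back at 18. MeMgBr (THF, −78 → 0 °C) would add to both aldehydes to give 1,1'-{5-bromo-2-[3,4,5-trimethoxy-2-(3,4,5-trimethoxyphenoxy)phenoxy]-1,3-phenylene}diethanol F4 as a mixture of diastereomers. Dess–Martin periodinane would oxidise it to 1,1'-{5-bromo-2-[3,4,5-trimethoxy-2-(3,4,5-trimethoxyphenoxy)phenoxy]-1,3-phenylene}diethanone F5. Baeyer–Villiger oxidation of the methyl ketones (mCPBA, TFA, CH2Cl2), where the aryl group competes only with methyl, should give 5-bromo-2-[3,4,5-trimethoxy-2-(3,4,5-trimethoxyphenoxy)phenoxy]-1,3-phenylene diacetate F6, and K2CO3 in MeOH would cleave the acetates to 18.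

Step 13. Carbon–oxygen bond formation at copper may be slow between an electron-rich bromide and a phenol blocked on both ortho sides, so that protodebromination of 19 and oxidative degradation of the phenoxide overtake the coupling. The fallback sets out from 19 and comes back at 27. Miyaura borylation (B2pin2, Pd(dppf)Cl2, KOAc, dioxane, 90 °C) would give 2-{3,5-dimethoxy-4-[3,4,5-trimethoxy-2-(3,4,5-trimethoxyphenoxy)phenoxy]phenyl}-4,4,5,5-tetramethyl-1,3,2-dioxaborolane F7. Cleavage of the pinacol ester (NaIO4, NH4OAc, acetone/H2O) would give {3,5-dimethoxy-4-[3,4,5-trimethoxy-2-(3,4,5-trimethoxyphenoxy)phenoxy]phenyl}boronic acid F8. Chan–Lam–Evans coupling of this acid with 26 (Cu(OAc)2, pyridine, 4 Å molecular sieves, air, CH2Cl2, rt) should give 27 by an oxidative pathway at room temperature that needs no aryl halide activation.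

**Further compounds**

F1 | step 3 | 3,4-bis(3,4,5-trimethoxyphenoxy)cyclobut-3-ene-1,2-dione | O=C1C(=O)C(Oc2cc(OC)c(OC)c(OC)c2)=C1Oc1cc(OC)c(OC)c(OC)c1
F2 | step 3 | lithium 1-(1-methoxyvinyl)-4-oxo-2,3-bis(3,4,5-trimethoxyphenoxy)cyclobut-2-en-1-olate (racemic) | [Li]OC1(C(=C)OC)C(Oc2cc(OC)c(OC)c(OC)c2)=C(Oc2cc(OC)c(OC)c(OC)c2)C1=O
F3 | step 3 | 4-methoxy-4-(1-methoxyvinyl)-2,3-bis(3,4,5-trimethoxyphenoxy)cyclobut-2-en-1-one (racemic) | O=C1C(Oc2cc(OC)c(OC)c(OC)c2)=C(Oc2cc(OC)c(OC)c(OC)c2)C1(OC)C(=C)OC
F4 | step 8 | 1,1'-{5-bromo-2-[3,4,5-trimethoxy-2-(3,4,5-trimethoxyphenoxy)phenoxy]-1,3-phenylene}diethanol (mixture of diastereomers) | CC(O)c1cc(Br)cc(C(C)O)c1Oc1cc(OC)c(OC)c(OC)c1Oc1cc(OC)c(OC)c(OC)c1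
F5 | step 8 | 1,1'-{5-bromo-2-[3,4,5-trimethoxy-2-(3,4,5-trimethoxyphenoxy)phenoxy]-1,3-phenylene}diethanone | CC(=O)c1cc(Br)cc(C(C)=O)c1Oc1cc(OC)c(OC)c(OC)c1Oc1cc(OC)c(OC)c(OC)c1
F6 | step 8 | 5-bromo-2-[3,4,5-trimethoxy-2-(3,4,5-trimethoxyphenoxy)phenoxy]-1,3-phenylene diacetate | CC(=O)Oc1cc(Br)cc(OC(C)=O)c1Oc1cc(OC)c(OC)c(OC)c1Oc1cc(OC)c(OC)c(OC)c1
F7 | step 13 | 2-{3,5-dimethoxy-4-[3,4,5-trimethoxy-2-(3,4,5-trimethoxyphenoxy)phenoxy]phenyl}-4,4,5,5-tetramethyl-1,3,2-dioxaborolane | COc1cc(B2OC(C)(C)C(C)(C)O2)cc(OC)c1Oc1cc(OC)c(OC)c(OC)c1Oc1cc(OC)c(OC)c(OC)c1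
F8 | step 13 | {3,5-dimethoxy-4-[3,4,5-trimethoxy-2-(3,4,5-trimethoxyphenoxy)phenoxy]phenyl}boronic acid | COc1cc(B(O)O)cc(OC)c1Oc1cc(OC)c(OC)c(OC)c1Oc1cc(OC)c(OC)c(OC)c1
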